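**Plan**
- Retrosynthetic cuts, in order: the acetate and the alkyne silyl group; C3=C4 (Peterson olefination of a C4 aldehyde that comes from an allyl group on C6); then, in one operation, O–C6, C7–Cl and C9–Cl; then C13–Br, O–C12 and C7–C8.
- Enabling feature: the ring oxygen and the chlorine-bearing C9 are joined by the three-carbon bridge C6–C7–C8, so O, C6, C7, C8, C9 can form a five-membered ring. The oxocane (O, C6–C12) is therefore a 2,5-cis-oxolane (ring A: O, C9, C10, C11, C12) whose O–C9 bond was cut by chloride, and the O–C6/C7–Cl pair is the anti adduct of that oxygen and chlorine to a Z C6=C7 alkene.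
- Forward order of rings: ring A by 5-exo opening of a C12–C13 epoxide by the C9 hydroxyl; ring B (O, C9, C8, C7, C6) as a bicyclic oxonium ion; rings A and B merge into the eight-membered ring when chloride cuts the shared O–C9 bond.
- Chain: (E)-hex-3-enal plus vinyl Grignard (C8–C15); epoxide opening at C8 by the acetylide of pent-1-en-4-yne (C4–C7 plus one carbon later lost to ozone); a bis-silylpropyne for C1–C3.
- Stereochemistry: C9/C10 from a Sharpless kinetic-resolution epoxidation; C12/C13 from a Shi epoxidation (C12 inverted on ring closure, C13 inverted by bromide); C6/C7/C9 in the key step (anti addition to the Z alkene from the Lindlar step, exo transition state, inversion at C9); Z C3=C4 from the Peterson step.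

Key step: step 9

Remark: atoms are numbered along the C15 chain of the target (C1≡C2, C3=C4, C5, C6–O, C7–Cl, C8, C9–Cl, C10–OAc, C11, C12–O, C13–Br, C14, C15). Et2SCl·SbCl6 is taken as a preformed salt (from Et2S, Cl2 and SbCl5), and the L-fructose-derived epoxidation ketone as purchasable.

**Route**

Step 1
Reactants: 1 (E)-hex-3-en-1-ol
Product: 2 (E)-hex-3-enal
Conditions: Dess–Martin periodinane, NaHCO3, CH2Cl2, 0 °C; used at once as a solution
Reagents that add atoms: none
Why: Dess–Martin oxidation is neutral enough to give the β,γ-unsaturated aldehyde without moving the E double bond into conjugation.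

Step 2
Reactants: 2 (E)-hex-3-enal
Product: 3 rac-(E)-octa-1,5-dien-3-ol
Conditions: CH2=CHMgBr, THF, −78 °C; then aqueous work-up
Reagents that add atoms: vinylmagnesium bromide, C=C[Mg]Br
Why: Grignard 1,2-addition to the aldehyde at low temperature should give the racemic allylic carbinol (C10) that the next step resolves.

Step 3
Reactants: 3 rac-(E)-octa-1,5-dien-3-ol
Product: 4 (1S,3E)-1-[(2R)-oxiran-2-yl]hex-3-en-1-ol
Conditions: Ti(OiPr)4 (0.1 equiv), L-(+)-diisopropyl tartrate (0.12 equiv), t-BuOOH (0.45 equiv), 4 Å molecular sieves, CH2Cl2, −20 °C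
Reagents that add atoms: tert-butyl hydroperoxide, CC(C)(C)OO
Why: In this Sharpless kinetic-resolution epoxidation the (S)-carbinol is the fast-reacting antipode with the L-tartrate and is epoxidised only at the allylic vinyl group, anti to the hydroxyl, which sets C9 (R) by reagent control and C10 (S) by resolution while (R)-3 and the homoallylic E alkene stay untouched.

Step 4
Reactants: 4 (1S,3E)-1-[(2R)-oxiran-2-yl]hex-3-en-1-ol
Product: 5 tert-butyl{[(1S,3E)-1-[(2R)-oxiran-2-yl]hex-3-en-1-yl]oxy}dimethylsilane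
Conditions: t-BuMe2SiCl, imidazole, DMF, 0 °C → rt
Reagents that add atoms: tert-butyldimethylsilyl chloride, CC(C)(C)[Si](C)(C)Cl
Why: Standard silylation of the secondary alcohol, chosen because a silyl ether on the C10 oxygen cannot take part at C9 in step 9 as an ester would.

Step 5
Reactants: 5 tert-butyl{[(1S,3E)-1-[(2R)-oxiran-2-yl]hex-3-en-1-yl]oxy}dimethylsilane; 6 pent-1-en-4-yne
Product: 8 (7R,8S,10E)-8-[(tert-butyldimethylsilyl)oxy]trideca-1,10-dien-4-yn-7-ol, via lithium pent-4-en-1-yn-1-ide 7 (not isolated)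
Conditions: 6 (1.5 equiv), n-BuLi, THF, −78 °C; BF3·OEt2; then 5, −78 °C
Reagents that add atoms: none
Why: BF3-promoted opening of the terminal epoxide by the lithium acetylide at the unsubstituted carbon C8 should form the C7–C8 bond and free the C9 hydroxyl with its configuration untouched.

Step 6
Reactants: 8 (7R,8S,10E)-8-[(tert-butyldimethylsilyl)oxy]trideca-1,10-dien-4-yn-7-ol
Product: 10 (1S)-1-[(2R,4S,5R)-4-[(tert-butyldimethylsilyl)oxy]-5-(hex-5-en-2-yn-1-yl)oxolan-2-yl]propan-1-ol, via hydroxy epoxide 9 (not isolated)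
Conditions: 1,2:4,5-di-O-isopropylidene-β-L-erythro-2,3-hexodiulo-2,6-pyranose (0.3 equiv; the L-fructose-derived antipode of the Shi ketone), KHSO5 (as 2KHSO5·KHSO4·K2SO4), K2CO3, Bu4NHSO4, MeCN/CH2(OMe)2–aq. Na2B4O7, 0 °C; then camphorsulfonic acid (cat.), CH2Cl2, 0 °C
Reagents that add atoms: potassium peroxymonosulfate, [K+].[O-]S(=O)(=O)OO
Why: Shi epoxidation by the chiral dioxirane should take the E-disubstituted C12=C13 alkene in preference to the vinyl group and the alkyne and give the (12S,13S)-epoxide under reagent control, after which acid lets the C9 hydroxyl open it 5-exo at C12 with inversion, closing the 2,5-cis-oxolane (ring A) and leaving the (13S)-alcohol.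

Step 7
Reactants: 10 (1S)-1-[(2R,4S,5R)-4-[(tert-butyldimethylsilyl)oxy]-5-(hex-5-en-2-yn-1-yl)oxolan-2-yl]propan-1-ol
Product: 11 (1S)-1-[(2R,4S,5R)-4-[(tert-butyldimethylsilyl)oxy]-5-[(2Z)-hexa-2,5-dien-1-yl]oxolan-2-yl]propan-1-ol
Conditions: H2 (1 atm), Pd/CaCO3 poisoned with Pb(OAc)2, quinoline, EtOAc, rt, stopped after 1 equiv of H2
Reagents that add atoms: none
Why: Lindlar semi-hydrogenation adds hydrogen syn to the internal alkyne and should stop at the Z C6=C7 alkene, the geometry that step 9 turns into the cis relation of the C6 side chain and the C7 chlorine.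

Step 8
Reactants: 11 (1S)-1-[(2R,4S,5R)-4-[(tert-butyldimethylsilyl)oxy]-5-[(2Z)-hexa-2,5-dien-1-yl]oxolan-2-yl]propan-1-ol
Product: 12 {[(2R,3S,5R)-5-[(1R)-1-bromopropyl]-2-[(2Z)-hexa-2,5-dien-1-yl]oxolan-3-yl]oxy}(tert-butyl)dimethylsilane
Conditions: CBr4, (n-C8H17)3P, toluene, 70 °C
Reagents that add atoms: carbon tetrabromide, BrC(Br)(Br)Br
Why: Appel-type bromination through the alkoxyphosphonium salt should replace the C13 oxygen by bromide with inversion, (13S)-OH to (13R)-Br, as is usual for carbinols next to a ring-ether carbon.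

Step 9
Reactants: 12 {[(2R,3S,5R)-5-[(1R)-1-bromopropyl]-2-[(2Z)-hexa-2,5-dien-1-yl]oxolan-3-yl]oxy}(tert-butyl)dimethylsilane
Product: 14 {[(2S,3S,5S,6S,8R)-8-[(1R)-1-bromopropyl]-3,5-dichloro-2-(prop-2-en-1-yl)oxocan-6-yl]oxy}(tert-butyl)dimethylsilane, via bicyclic oxonium ion 13 (not isolated)
Conditions: Et2SCl·SbCl6 (1.05 equiv), MeNO2/CH2Cl2, −40 °C, 10 min; then n-Bu4NCl (3 equiv), −40 → 0 °C
Reagents that add atoms: chlorodiethylsulfonium hexachloroantimonate, CC[S+](Cl)CC.Cl[Sb-](Cl)(Cl)(Cl)(Cl)Cl; tetrabutylammonium chloride, CCCC[N+](CCCC)(CCCC)CCCC.[Cl-]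
Why: Proposed new method: the chlorosulfonium salt transfers Cl+ to the Z C6=C7 alkene of 12 and the oxolane oxygen attacks C6 anti to the chlorine in a 5-endo closure (ring B: O, C9, C8, C7, C6), which gives the cis-fused 1-oxoniabicyclo[3.3.0]octane 13; added chloride then attacks the ring-fusion carbon C9 from the back, cuts the shared C9–O bond and so merges rings A and B into the oxocane (a ring expansion by three atoms, not a direct eight-membered closure). The closest known reaction type is the bromonium-induced ring expansion of oxolanes that carry a homoallylic alkene, which runs through the same kind of bicyclic oxonium ion with Et2SBr·SbBrCl5 and internal capture, together with the known opening of such oxonium ions by halide; the chloronium trigger and the capture of C9 by external chloride are the untested parts. C6 and C7 come from the anti addition of oxygen and chlorine to the Z alkene (side chain and chlorine cis on the ring), and the alkene face is fixed by the bicyclo[3.3.0] transition state, in which the C5 chain lies exo and the other face would push it against the endo 1-bromopropyl group on C12 of the 2,5-cis-oxolane; C9 is formed by inversion of the (R)-C–O centre that stems from step 3. The step needs chloronium formation at the internal alkene and not at the vinyl group (higher substitution and assistance by the oxygen), ether capture and not vicinal dichlorination (no free chloride before the oxonium salt has formed), and opening at C9 and not at C6 or C12 (both of these carry a β-halogen, C12 also a branched neighbour, and only cleavage of the shared bond relieves both five-membered rings). The C10 silyl ether is trans to the C8 arm and cannot reach C7, and it is used in place of the acetate because an acyloxy group would itself attack C9.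

Step 10
Reactants: 14 {[(2S,3S,5S,6S,8R)-8-[(1R)-1-bromopropyl]-3,5-dichloro-2-(prop-2-en-1-yl)oxocan-6-yl]oxy}(tert-butyl)dimethylsilane
Product: 16 2-[(2S,3S,5S,6S,8R)-8-[(1R)-1-bromopropyl]-6-[(tert-butyldimethylsilyl)oxy]-3,5-dichlorooxocan-2-yl]acetaldehyde, via ozonide 15 (not isolated)
Conditions: O3, CH2Cl2, −78 °C; then PPh3, −78 °C → rt
Reagents that add atoms: ozone, [O-][O+]=O
Why: Ozonolysis with reductive work-up should cleave the only remaining alkene, the terminal vinyl group, to the C4 aldehyde, since the halides and the silyl ether are inert to ozone.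

Step 11
Reactants: 16 2-[(2S,3S,5S,6S,8R)-8-[(1R)-1-bromopropyl]-6-[(tert-butyldimethylsilyl)oxy]-3,5-dichlorooxocan-2-yl]acetaldehyde; 17 1,3-bis(triisopropylsilyl)propyne
Product: 19 {[(2S,3S,5S,6S,8R)-8-[(1R)-1-bromopropyl]-3,5-dichloro-2-[(2Z)-5-(triisopropylsilyl)pent-2-en-4-yn-1-yl]oxocan-6-yl]oxy}(tert-butyl)dimethylsilane, via lithiated bis-silylpropyne 18 (not isolated)
Conditions: 17, n-BuLi, THF, −20 °C; then 16, −78 → −20 °C
Reagents that add atoms: none
Why: In this Peterson olefination the bulky triisopropylsilyl groups of the lithiated propyne steer the addition so that syn loss of silanolate gives the Z enyne, which sets the C3=C4 geometry.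

Step 12
Reactants: 19 {[(2S,3S,5S,6S,8R)-8-[(1R)-1-bromopropyl]-3,5-dichloro-2-[(2Z)-5-(triisopropylsilyl)pent-2-en-4-yn-1-yl]oxocan-6-yl]oxy}(tert-butyl)dimethylsilane
Product: 20 (2S,3S,5S,6S,8R)-8-[(1R)-1-bromopropyl]-3,5-dichloro-2-[(2Z)-5-(triisopropylsilyl)pent-2-en-4-yn-1-yl]oxocan-6-ol
Conditions: HF·pyridine, pyridine, THF, 0 °C → rt
Reagents that add atoms: none
Why: Acidic fluoride should remove the secondary silyl ether while the alkynylsilane survives, and it avoids a basic alkoxide next to the anti C9 chloride that could close an epoxide.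

Step 13
Reactants: 20 (2S,3S,5S,6S,8R)-8-[(1R)-1-bromopropyl]-3,5-dichloro-2-[(2Z)-5-(triisopropylsilyl)pent-2-en-4-yn-1-yl]oxocan-6-ol
Product: 21 (2S,3S,5S,6S,8R)-8-[(1R)-1-bromopropyl]-3,5-dichloro-2-[(2Z)-5-(triisopropylsilyl)pent-2-en-4-yn-1-yl]oxocan-6-yl acetate
Conditions: Ac2O, pyridine, 4-(dimethylamino)pyridine (cat.), CH2Cl2, 0 °C → rt
Reagents that add atoms: acetic anhydride, CC(=O)OC(C)=O
Why: Standard acylation of the hindered secondary alcohol under conditions too weakly basic to touch the halides.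

Step 14
Reactants: 21 (2S,3S,5S,6S,8R)-8-[(1R)-1-bromopropyl]-3,5-dichloro-2-[(2Z)-5-(triisopropylsilyl)pent-2-en-4-yn-1-yl]oxocan-6-yl acetate
Product: 22 (2S,3S,5S,6S,8R)-8-[(1R)-1-bromopropyl]-3,5-dichloro-2-[(2Z)-pent-2-en-4-yn-1-yl]oxocan-6-yl acetate (target)
Conditions: n-Bu4NF, AcOH (1 : 1), THF, 0 °C → rt
Reagents that add atoms: none
Why: Buffered fluoride should cleave the C(sp)–Si bond of the alkynylsilane to the terminal alkyne without hydrolysing the acetate or eliminating the halides.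

**Compound list**

1 | (E)-hex-3-en-1-ol | CC/C=C/CCO | starting material
2 | (E)-hex-3-enal | CC/C=C/CC=O | intermediate
3 | rac-(E)-octa-1,5-dien-3-ol | CC/C=C/CC(O)C=C | intermediate
4 | (1S,3E)-1-[(2R)-oxiran-2-yl]hex-3-en-1-ol | CC/C=C/C[C@H](O)[C@H]1CO1 | intermediate
5 | tert-butyl{[(1S,3E)-1-[(2R)-oxiran-2-yl]hex-3-en-1-yl]oxy}dimethylsilane | CC/C=C/C[C@H](O[Si](C)(C)C(C)(C)C)[C@H]1CO1 | intermediate
6 | pent-1-en-4-yne | C=CCC#C | starting material
7 | lithium pent-4-en-1-yn-1-ide (not isolated) | [Li]C#CCC=C | intermediate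
8 | (7R,8S,10E)-8-[(tert-butyldimethylsilyl)oxy]trideca-1,10-dien-4-yn-7-ol | C=CCC#CC[C@@H](O)[C@@H](O[Si](C)(C)C(C)(C)C)C/C=C/CC | intermediate
9 | (7R,8S)-8-[(tert-butyldimethylsilyl)oxy]-9-[(2S,3S)-3-ethyloxiran-2-yl]non-1-en-4-yn-7-ol (not isolated) | C=CCC#CC[C@@H](O)[C@@H](O[Si](C)(C)C(C)(C)C)C[C@@H]1O[C@H]1CC | intermediate
10 | (1S)-1-[(2R,4S,5R)-4-[(tert-butyldimethylsilyl)oxy]-5-(hex-5-en-2-yn-1-yl)oxolan-2-yl]propan-1-ol | C=CCC#CC[C@H]1O[C@H](C[C@@H]1O[Si](C)(C)C(C)(C)C)[C@@H](O)CC | intermediate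
11 | (1S)-1-[(2R,4S,5R)-4-[(tert-butyldimethylsilyl)oxy]-5-[(2Z)-hexa-2,5-dien-1-yl]oxolan-2-yl]propan-1-ol | C=CC/C=C\C[C@H]1O[C@H](C[C@@H]1O[Si](C)(C)C(C)(C)C)[C@@H](O)CC | intermediate
12 | {[(2R,3S,5R)-5-[(1R)-1-bromopropyl]-2-[(2Z)-hexa-2,5-dien-1-yl]oxolan-3-yl]oxy}(tert-butyl)dimethylsilane | C=CC/C=C\C[C@H]1O[C@H](C[C@@H]1O[Si](C)(C)C(C)(C)C)[C@H](Br)CC | intermediate
13 | (2S,3S,5R,6S,8R)-8-[(1R)-1-bromopropyl]-6-[(tert-butyldimethylsilyl)oxy]-3-chloro-2-(prop-2-en-1-yl)-1-oxoniabicyclo[3.3.0]octane (cation, not isolated; SbCl6 salt in step 9) | C=CC[C@H]1[C@@H](Cl)C[C@@H]2[C@@H](O[Si](C)(C)C(C)(C)C)C[C@H]([C@H](Br)CC)[O+]12 | intermediate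
14 | {[(2S,3S,5S,6S,8R)-8-[(1R)-1-bromopropyl]-3,5-dichloro-2-(prop-2-en-1-yl)oxocan-6-yl]oxy}(tert-butyl)dimethylsilane | C=CC[C@@H]1O[C@@H]([C@H](Br)CC)C[C@H](O[Si](C)(C)C(C)(C)C)[C@@H](Cl)C[C@@H]1Cl | intermediate
15 | ozonide of 14, 3-(oxocan-2-ylmethyl)-1,2,4-trioxolane (not isolated; trioxolane carbon unassigned) | C1OOC(C[C@@H]2O[C@@H]([C@H](Br)CC)C[C@H](O[Si](C)(C)C(C)(C)C)[C@@H](Cl)C[C@@H]2Cl)O1 | intermediate
16 | 2-[(2S,3S,5S,6S,8R)-8-[(1R)-1-bromopropyl]-6-[(tert-butyldimethylsilyl)oxy]-3,5-dichlorooxocan-2-yl]acetaldehyde | O=CC[C@@H]1O[C@@H]([C@H](Br)CC)C[C@H](O[Si](C)(C)C(C)(C)C)[C@@H](Cl)C[C@@H]1Cl | intermediate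
17 | 1,3-bis(triisopropylsilyl)propyne | CC(C)[Si](CC#C[Si](C(C)C)(C(C)C)C(C)C)(C(C)C)C(C)C | starting material
18 | 1-lithio-1,3-bis(triisopropylsilyl)prop-2-yne (not isolated) | [Li]C(C#C[Si](C(C)C)(C(C)C)C(C)C)[Si](C(C)C)(C(C)C)C(C)C | intermediate
19 | {[(2S,3S,5S,6S,8R)-8-[(1R)-1-bromopropyl]-3,5-dichloro-2-[(2Z)-5-(triisopropylsilyl)pent-2-en-4-yn-1-yl]oxocan-6-yl]oxy}(tert-butyl)dimethylsilane | CC(C)[Si](C#C/C=C\C[C@@H]1O[C@@H]([C@H](Br)CC)C[C@H](O[Si](C)(C)C(C)(C)C)[C@@H](Cl)C[C@@H]1Cl)(C(C)C)C(C)C | intermediate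
20 | (2S,3S,5S,6S,8R)-8-[(1R)-1-bromopropyl]-3,5-dichloro-2-[(2Z)-5-(triisopropylsilyl)pent-2-en-4-yn-1-yl]oxocan-6-ol | CC(C)[Si](C#C/C=C\C[C@@H]1O[C@@H]([C@H](Br)CC)C[C@H](O)[C@@H](Cl)C[C@@H]1Cl)(C(C)C)C(C)C | intermediate
21 | (2S,3S,5S,6S,8R)-8-[(1R)-1-bromopropyl]-3,5-dichloro-2-[(2Z)-5-(triisopropylsilyl)pent-2-en-4-yn-1-yl]oxocan-6-yl acetate | CC(C)[Si](C#C/C=C\C[C@@H]1O[C@@H]([C@H](Br)CC)C[C@H](OC(C)=O)[C@@H](Cl)C[C@@H]1Cl)(C(C)C)C(C)C | intermediate
22 | (2S,3S,5S,6S,8R)-8-[(1R)-1-bromopropyl]-3,5-dichloro-2-[(2Z)-pent-2-en-4-yn-1-yl]oxocan-6-yl acetate | C#C/C=C\C[C@@H]1O[C@@H]([C@H](Br)CC)C[C@H](OC(C)=O)[C@@H](Cl)C[C@@H]1Cl | target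

**Step count and risks**

Total steps: 14. Longest linear sequence: 14 steps (1 → 22); 6 and 17 are purchased.

Step 9 (labelled). What may go wrong: vicinal dichlorination of the alkene outruns capture by the ether oxygen; chloride opens the oxonium ion at C6 or C12 and not at the ring-fusion carbon; chlorine is delivered to the wrong alkene face; or the released sulfide is alkylated by the oxonium ion. The fallback uses known reaction types only: the oxonium ion is reached by displacement, with C6 and C7 set beforehand. It sets out from 5 and returns at 14. Epoxide 5 is opened with CH2=CHCH2MgBr and CuI (cat.) to (5R,6S,8E)-6-[(tert-butyldimethylsilyl)oxy]undeca-1,8-dien-5-ol F1. Epoxidation as in step 6 gives the hydroxy epoxide F2, which closes with camphorsulfonic acid to the oxolane alcohol F3. CBr4/(n-C8H17)3P gives the bromide F4. Ozone gives the ozonide F5, which PPh3 reduces to the aldehyde F6. Enamine-catalysed α-chlorination (N-chlorosuccinimide, trans-2,5-diphenylpyrrolidine of the antipode that gives the 2S chloride) gives the α-chloro aldehyde F7. Allylboronic acid pinacol ester adds under dipole (Cornforth-type) control to give the anti chlorohydrin F8. Tf2O and 2,6-di-tert-butyl-4-methylpyridine at −78 °C give the triflate F9, which the oxolane oxygen displaces at C6 with inversion in a 5-exo-tet closure to the same oxonium ion 13 (as its triflate), and n-Bu4NCl opens it to 14. Only the site of the chloride opening then remains open.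

Step 8. What may go wrong: the oxolane oxygen takes part in the displacement at C13 (ring expansion to a bromotetrahydropyran, or elimination), and later the C13 bromine takes part in the oxonium ion of step 9. The fallback introduces bromine after the ring expansion; it sets out from 11 and returns at 14. Alcohol 11 is silylated (Et3SiOTf, 2,6-lutidine) to the triethylsilyl ether F10. The conditions of step 9 give the oxonium ion F11 and then the oxocane F12. Pyridinium p-toluenesulfonate in MeOH removes only the triethylsilyl group to give the alcohol F13. CBr4/(n-C8H17)3P in toluene at 70 °C then gives 14 with inversion, the usual late bromination of Laurencia-type oxocanes.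

Step 11. What may go wrong: enolisation or β-elimination of the β-alkoxy aldehyde by the basic lithium reagent, and erosion of the Z geometry. The fallback builds the enyne in two steps; it sets out from 16 and returns at 19. Stork–Zhao olefination (Ph3P(CH2I)I, NaN(SiMe3)2, THF, −78 °C) gives the (Z)-vinyl iodide F14, and Sonogashira coupling with (triisopropylsilyl)acetylene (Pd(PPh3)4, CuI, i-Pr2NH) gives 19 with retention of the alkene geometry.

**Further compounds**

F1 | step 9 | (5R,6S,8E)-6-[(tert-butyldimethylsilyl)oxy]undeca-1,8-dien-5-ol | C=CCC[C@@H](O)[C@@H](O[Si](C)(C)C(C)(C)C)C/C=C/CC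
F2 | step 9 | (5R,6S)-6-[(tert-butyldimethylsilyl)oxy]-7-[(2S,3S)-3-ethyloxiran-2-yl]hept-1-en-5-ol (not isolated) | C=CCC[C@@H](O)[C@@H](O[Si](C)(C)C(C)(C)C)C[C@@H]1O[C@H]1CC
F3 | step 9 | (1S)-1-[(2R,4S,5R)-5-(but-3-en-1-yl)-4-[(tert-butyldimethylsilyl)oxy]oxolan-2-yl]propan-1-ol | C=CCC[C@H]1O[C@H](C[C@@H]1O[Si](C)(C)C(C)(C)C)[C@@H](O)CC
F4 | step 9 | {[(2R,3S,5R)-5-[(1R)-1-bromopropyl]-2-(but-3-en-1-yl)oxolan-3-yl]oxy}(tert-butyl)dimethylsilane | C=CCC[C@H]1O[C@H](C[C@@H]1O[Si](C)(C)C(C)(C)C)[C@H](Br)CC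
F5 | step 9 | ozonide of F4, 3-substituted 1,2,4-trioxolane (not isolated) | C1OOC(CC[C@H]2O[C@H](C[C@@H]2O[Si](C)(C)C(C)(C)C)[C@H](Br)CC)O1
F6 | step 9 | 3-[(2R,3S,5R)-5-[(1R)-1-bromopropyl]-3-[(tert-butyldimethylsilyl)oxy]oxolan-2-yl]propanal | O=CCC[C@H]1O[C@H](C[C@@H]1O[Si](C)(C)C(C)(C)C)[C@H](Br)CC
F7 | step 9 | (2S)-3-[(2R,3S,5R)-5-[(1R)-1-bromopropyl]-3-[(tert-butyldimethylsilyl)oxy]oxolan-2-yl]-2-chloropropanal | O=C[C@@H](Cl)C[C@H]1O[C@H](C[C@@H]1O[Si](C)(C)C(C)(C)C)[C@H](Br)CC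
F8 | step 9 | (4R,5S)-6-[(2R,3S,5R)-5-[(1R)-1-bromopropyl]-3-[(tert-butyldimethylsilyl)oxy]oxolan-2-yl]-5-chlorohex-1-en-4-ol | C=CC[C@@H](O)[C@@H](Cl)C[C@H]1O[C@H](C[C@@H]1O[Si](C)(C)C(C)(C)C)[C@H](Br)CC
F9 | step 9 | trifluoromethanesulfonate of F8 (not isolated) | C=CC[C@@H](OS(=O)(=O)C(F)(F)F)[C@@H](Cl)C[C@H]1O[C@H](C[C@@H]1O[Si](C)(C)C(C)(C)C)[C@H](Br)CC
F10 | step 8 | tert-butyl{[(2R,3S,5R)-2-[(2Z)-hexa-2,5-dien-1-yl]-5-[(1S)-1-[(triethylsilyl)oxy]propyl]oxolan-3-yl]oxy}dimethylsilane | C=CC/C=C\C[C@H]1O[C@H](C[C@@H]1O[Si](C)(C)C(C)(C)C)[C@@H](O[Si](CC)(CC)CC)CC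
F11 | step 8 | (2S,3S,5R,6S,8R)-6-[(tert-butyldimethylsilyl)oxy]-3-chloro-2-(prop-2-en-1-yl)-8-[(1S)-1-[(triethylsilyl)oxy]propyl]-1-oxoniabicyclo[3.3.0]octane (cation, not isolated) | C=CC[C@H]1[C@@H](Cl)C[C@@H]2[C@@H](O[Si](C)(C)C(C)(C)C)C[C@H]([C@@H](O[Si](CC)(CC)CC)CC)[O+]12
F12 | step 8 | tert-butyl{[(2S,3S,5S,6S,8R)-3,5-dichloro-2-(prop-2-en-1-yl)-8-[(1S)-1-[(triethylsilyl)oxy]propyl]oxocan-6-yl]oxy}dimethylsilane | C=CC[C@@H]1O[C@@H]([C@@H](O[Si](CC)(CC)CC)CC)C[C@H](O[Si](C)(C)C(C)(C)C)[C@@H](Cl)C[C@@H]1Cl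
F13 | step 8 | (1S)-1-[(2R,4S,5S,7S,8S)-4-[(tert-butyldimethylsilyl)oxy]-5,7-dichloro-8-(prop-2-en-1-yl)oxocan-2-yl]propan-1-ol | C=CC[C@@H]1O[C@@H]([C@@H](O)CC)C[C@H](O[Si](C)(C)C(C)(C)C)[C@@H](Cl)C[C@@H]1Cl
F14 | step 11 | tert-butyl{[(2S,3S,5S,6S,8R)-8-[(1R)-1-bromopropyl]-3,5-dichloro-2-[(2Z)-3-iodoprop-2-en-1-yl]oxocan-6-yl]oxy}dimethylsilane | I/C=C\C[C@@H]1O[C@@H]([C@H](Br)CC)C[C@H](O[Si](C)(C)C(C)(C)C)[C@@H](Cl)C[C@@H]1Cl
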